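## Structural features

The target is a 3,4-dihydroisocoumarin (isochroman-1-one): a benzene ring (ring A) fused across C4a–C8a to a six-membered δ-lactone (ring B) made of C1(=O), O2, C3 and C4. Ring A is 1,2,3,5-tetrasubstituted: C8a carries the lactone carbonyl and lies between the free phenol at C8 and C4a (which carries the C4 methylene), C6 carries a methoxy group, and C5 and C7 carry hydrogen. C3 is the only stereocentre, (R)-configured, and bears an unbranched eleven-carbon chain ending in a primary alcohol, so the task is absolute control at one isolated centre with no neighbouring stereocentre to relay from. The sensitive sites are the lactone (opened by hydroxide or alkoxide), the C8 phenol hydrogen-bonded to the C1 carbonyl, and the homobenzylic C3–O bond, which could be lost by elimination towards C4 under forcing conditions; C3 is not α to a carbonyl and cannot epimerise by enolisation. The real difficulties are the regiodefined assembly of the contiguous C8–C8a–C4a substitution together with the meta oxygen at C6, the differentiation of the two ring oxygens (methyl ether at C6, free hydroxyl at C8), and the secure placement of the remote carbinol configuration on a long chain whose terminal hydroxyl must stay masked through organometallic steps. The key step uses the fact that, read around ring A, C8(O)–C7(H)–C6(O)–C5(H) is a four-carbon unit oxygenated at its first and third carbons, that is a 1,3-dialkoxy diene, while C8a (carboxyl-bearing) and C4a (alkyl-bearing) are two adjacent carbons that match the α- and β-carbons of a 2-alkynoate. Because the C8 oxygen ends up peri to the carbonyl, it can later be told apart from the C6 oxygen by chelation.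

## Logic of the disconnections

**18 ⇒ 17.** Forwards, the O–CH3 bond on the C8 oxygen is cut; backwards, the phenol is capped as a methyl ether. Both ring oxygens then travel as identical, robust methyl ethers through organometallic, thermal and acidic steps, and no phenol protecting group is needed. The gain is that the oxygenated half of ring A can come from a simple bis(enol ether). The forward step must be site-selective: only the ether that can chelate to the C1 carbonyl may fall, while the C6 ether, the lactone and the free primary alcohol survive.

**17 ⇒ 15 (through 16).** The acyl C1–O2 bond of ring B is cut and both hydroxyls are capped with the same silyl group. This dissolves ring B and leaves a monocyclic benzoate with an acyclic side chain. One acidic operation should remove both silyl groups and close the ring. The forward step must not ionise or eliminate the homobenzylic carbinol, and the secondary alcohol has to attack a benzoate with two ortho substituents, which is acceptable because the attack is intramolecular and six-membered.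

**15 ⇒ 10 + 13 (through 14).** The ring A bonds C8–C8a and C5–C4a are cut, and a two-carbon bridge is formally put back across C5 and C8. The cut is made here because a carboxyl flanked by an oxygen and an alkyl group, with a second oxygen meta, is exactly what the polarity of a [4+2] addition delivers. It also leaves the stereocentre in an acyclic partner, two atoms away from the reacting carbons. Ring A disappears altogether, leaving a cyclic diene and a linear ynoate, neither of which has a regiochemical problem of its own. The forward step must pair the unsubstituted diene terminus with the β-carbon of the ynoate, the silyl ethers must survive neutral heating near 190 °C, and the bridge must be extruded completely.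

**13 ⇒ 12 ⇒ 11.** No skeletal bond is cut. One double bond of 13 is moved out of conjugation to give 12, and removal of two hydrogens from 12 leads back to a commercial arene. The forward steps must exclude acid, since the bis(enol ether) hydrolyses readily, and must push the conjugation equilibrium far enough for 13 to be used in excess.

**10 ⇒ 9 ⇒ 6 + 7 (through 8).** First the O–Si bond at the C5 oxygen is cut, then the C3–C4 bond between the alkyne and the methylene (ynoate numbering). This exposes an acetylide already carrying the ester and a terminal epoxide, so no later carboxylation is needed and the stereocentre is not a reaction site. The sixteen-carbon chain is split into a three-carbon and a thirteen-carbon piece. The forward step needs low temperature (the metallated ester is thermally fragile), Lewis acid activation of the epoxide, and exclusive attack at its CH2 terminus.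

**6 ⇒ 2 + 3 (through 4 and 5).** The C–C bond between the first and second methylene of the side chain, counted from the oxirane, is cut. The stereocentre is then bought in a three-carbon building block and the rest is an achiral C10 organometallic. The forward step must attack the ring carbon of 3 and not its chloromethyl carbon, and must then close the new oxirane cleanly, so that the configuration is carried over intact.

**2 ⇒ 1.** The O–Si bond is cut. The free hydroxyl is incompatible with organomagnesium formation, and a silyl ether is chosen because it is later removed in the same operation as the secondary one.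

## Other disconnections considered

**Alternative 1:** The cut removes O2 and joins C1 to C3, leading to the racemic indanone A1 (2-(11-hydroxyundecyl)-5,7-dimethoxyindan-1-one). Forwards, a Baeyer–Villiger monooxygenase with O2 and recycled NADPH would insert oxygen between C1 and C2 of A1, while mild base racemises the unreacted ketone through its enol, giving lactone A2, which is identical with 17.
- In its favour: a dynamic kinetic resolution could convert all of the racemate; the stereocentre and the ring oxygen would be set in one catalytic aerobic step at ambient temperature; the primary alcohol needs no protection; A1 should be reachable in three or four conventional steps.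
- Against it here: the electron-rich aryl group is intrinsically the better migrating group in a Criegee rearrangement, so the enzyme alone must enforce migration of the secondary alkyl carbon and at the same time distinguish the enantiomers. It must do this on a substrate with a lipophilic C11 chain and a methoxy group flanking the ketone, well outside the small 2-alkyl indanones for which such resolutions are established. Enzyme engineering, low aqueous solubility and the balance of racemisation rate against enzyme stability are open questions.
- Comparison: on step economy this alternative is the better one (roughly five steps to A2 against eight to 17), and it is greener. On structure it builds ring B on a bought arene, whereas the chosen plan builds ring A around a bought stereocentre. On mechanism its selectivity rests on a protein, while the chosen plan relies on substrate polarity and a chiral-pool centre. Both plans need the same final C8 demethylation, so they are equal there.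

**Alternative 2:** The cut removes the C4a–C4 and O2–C3 bonds, and before that the two hydrogens at C3 and C4. Forwards, [Cp*RhCl2]2 (trivalent rhodium) would metallate the only free ortho C–H of 2,4-dimethoxybenzoic acid A3 under carboxylate direction. The sulfoxonium ylide A4 (13-(tert-butyldimethylsilyloxy)-1-[dimethyl(oxo)-λ6-sulfanylidene]tridecan-2-one) would transfer its carbene carbon with loss of the sulfoxide, and cyclodehydration would give isocoumarin A5. Enantioselective hydrogenation of the C3=C4 enol-lactone bond would then give A6, and desilylation plus the C8 demethylation would finish.
- In its favour: A3 has a single ortho hydrogen, so the regiochemistry is automatic; the arene and its oxygens are bought; the route is convergent and short (about five to six steps), with no cryogenic or high-temperature step. On step economy it is better than the chosen plan.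
- Against it here: the stereocentre must be created late by face-selective hydrogenation of a trisubstituted enol ester embedded in a benzopyranone. The C3 substituent is an unbranched alkyl chain that offers little steric bias, and the C8 methoxy group and carbonyl can compete for the metal (for example with [Ir(cod)Cl]2 and a chiral bisphosphine, or Ru(OAc)2(binap)). The enantiomeric purity would have to be established and possibly upgraded, and over-reduction or ring opening is conceivable.
- Comparison: the chosen plan is longer but takes its configuration from the chiral pool and never touches C3 again. The two plans are equal in needing a terminal hydroxyl protecting group and the same final demethylation. Mechanistically the alternative forms one C–C and one C–O bond on an existing arene by organometallic steps, whereas the chosen plan forms two C–C bonds of a new arene by a pericyclic pair.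

**Alternative 3:** The cut is the C4a–C8a bond of ring A, leading to the diketo-dioxinone A7 (6-[(R)-6,17-bis(tert-butyldimethylsilyloxy)-2,4-dioxoheptadecyl]-2,2-dimethyl-4H-1,3-dioxin-4-one). Forwards, mild base then acid would make the dioxinone α-carbon add to the distal ketone; dehydration and enolisation would give the resorcylate A8. Methylation of its only free phenol would give A9, and desilylation would let the C3 hydroxyl open the dioxinone, closing ring B and releasing the C8 phenol.
- In its favour: the conditions are mild and biomimetic, and the dioxinone differentiates the two ring oxygens by construction. The C8 hydroxyl appears free at the end and only the C6 oxygen is ever methylated, so no demethylation is needed; on this point it is better than the chosen plan. It also avoids any step near 190 °C.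
- Against it here: A7 is a sensitive poly-β-carbonyl compound that must be assembled by successive Claisen-type acylations and is normally carried forward crude. The silyloxy group sits β to the distal ketone of A7, so the base and acid used for aromatisation also invite β-elimination, which would destroy the stereocentre; this liability is specific to this target. The chiral β-silyloxy acyl fragment still has to be made, most simply from the same epoxide as in the chosen plan, so the step count would be about the same or higher.
- Comparison: both plans create ring A de novo with the regiochemistry fixed by connectivity, so they are equal on that count. The alternative is ionic (aldol, dehydration) and mild but carries labile intermediates; the chosen plan is pericyclic, neutral and carries only stable, isolable intermediates.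

Key step: step 7

Remarks on the chemistry:
- No bond to C3 is made or broken after 3 is bought, and the priority order at that carbon (oxygen, then the CH2 on the chloro, oxirane, alkyne or aryl side, then the chain CH2) is the same in 3, 5, 6, 9, 10, 15, 16, 17 and 18, so the descriptor stays (R) throughout. The structures and descriptors of the key-step precursor, its product and the starting materials are mutually consistent; none needed correction.
- Two refinements to the precursor are made. Both hydroxyls carry the same silyl group, so one acidic operation frees them and closes ring B. The secondary silyl ether is installed with the silyl triflate and a hindered pyridine, so that no nucleophilic amine meets the ynoate.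
- 13 is taken into step 7 in excess as distilled, conjugation-enriched material; residual 12 is a spectator.

## Route

**Step 1**
Reactants: 1 10-bromodecan-1-ol
Product: 2 (10-bromodecyloxy)(tert-butyl)dimethylsilane
Conditions: TBSCl, imidazole, CH2Cl2, 0 °C → rt
Reagents that add atoms: tert-butyldimethylsilyl chloride (TBSCl), CC(C)(C)[Si](C)(C)Cl
Why: Routine silylation of a primary alcohol; the silyl ether removes the acidic proton that would quench the organomagnesium reagent of step 2.

**Step 2**
Reactants: 2 (10-bromodecyloxy)(tert-butyl)dimethylsilane; 3 (R)-epichlorohydrin
Product: 6 (R)-tert-butyldimethyl{[11-(oxiran-2-yl)undecyl]oxy}silane, via Grignard reagent 4 (not isolated), via chlorohydrin alkoxide 5 (not isolated)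
Conditions: Mg, THF, 45 °C; CuI (10 mol %), 3 (1.2 equiv), −30 → 0 °C; then 2 M aq. NaOH, rt
Reagents that add atoms: none
Why: Copper-catalysed Grignard opening of the oxirane at its unsubstituted ring carbon, then intramolecular Williamson closure with displacement of chloride; the stereocentre is never a reaction site, so (R)-3 should give (R)-6. A slight excess of 3 leaves no organomagnesium to attack the new epoxide.

**Step 3**
Reactants: 6 (R)-tert-butyldimethyl{[11-(oxiran-2-yl)undecyl]oxy}silane; 7 methyl propiolate
Product: 9 methyl (R)-5-hydroxy-16-(tert-butyldimethylsilyloxy)hexadec-2-ynoate, via lithium methyl propiolate 8 (not isolated)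
Conditions: 7 (2.5 equiv), n-BuLi, THF, −78 °C; BF3·OEt2; then 6, −78 °C; H2O quench
Reagents that add atoms: none
Why: Yamaguchi–Hirao alkynylation: the BF3-activated terminal epoxide is opened at its CH2 carbon by the lithium acetylide in an SN2 process, so the carbinol carbon keeps its configuration. The whole sequence stays at −78 °C because the metallated ester does not tolerate warming.

**Step 4**
Reactants: 9 methyl (R)-5-hydroxy-16-(tert-butyldimethylsilyloxy)hexadec-2-ynoate
Product: 10 methyl (R)-5,16-bis(tert-butyldimethylsilyloxy)hexadec-2-ynoate
Conditions: TBSOTf, 2,6-lutidine, CH2Cl2, −78 → 0 °C
Reagents that add atoms: tert-butyldimethylsilyl trifluoromethanesulfonate (TBSOTf), CC(C)(C)[Si](C)(C)OS(=O)(=O)C(F)(F)F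
Why: Silylation of a secondary alcohol with a silyl triflate and a hindered, non-nucleophilic base; nucleophilic amines such as imidazole are avoided because they can add in conjugate fashion to the ynoate.

**Step 5**
Reactants: 11 1,3-dimethoxybenzene
Product: 12 1,5-dimethoxycyclohexa-1,4-diene
Conditions: Li, liq. NH3, THF, t-BuOH, −78 → −33 °C; then MeOH, H2O
Reagents that add atoms: none
Why: Birch reduction; protonation occurs at the two ring carbons that leave both methoxy groups on sp2 carbons, giving the 2,5-dihydro arene. The work-up is kept basic because the bis(enol ether) is acid-labile.

**Step 6**
Reactants: 12 1,5-dimethoxycyclohexa-1,4-diene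
Product: 13 1,3-dimethoxycyclohexa-1,3-diene
Conditions: KOt-Bu (0.2 equiv), DMSO, rt, Ar; distillation
Reagents that add atoms: none
Why: Base-mediated prototropic conjugation (deprotonation at a doubly allylic methylene, reprotonation at the end of the pentadienyl anion) should favour the conjugated bis(enol ether), in which both methoxy groups sit on the diene.

**Step 7**
Reactants: 10 methyl (R)-5,16-bis(tert-butyldimethylsilyloxy)hexadec-2-ynoate; 13 1,3-dimethoxycyclohexa-1,3-diene
Product: 15 methyl (R)-2-[2,13-bis(tert-butyldimethylsilyloxy)tridecyl]-4,6-dimethoxybenzoate, via bicyclooctadiene adduct 14 (not isolated)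
Conditions: 13 (3 equiv), BHT (cat.), neat, Ar, sealed tube, 190 °C
Reagents that add atoms: none
Why: A concerted, asynchronous, normal-electron-demand [4+2] addition of the electron-rich diene 13 to the electron-poor ynoate 10 should give the bicyclo[2.2.2]octa-2,5-diene 14, which at the same temperature undergoes retro-[4+2] loss of its saturated two-carbon bridge; aromatisation and escape of the gas make the sequence irreversible. The closest known reaction type is the Alder–Rickert reaction of methoxy-substituted cyclohexa-1,3-dienes with 2-alkynoates, which gives methoxylated benzoates. Ring A is closed by intermolecular cycloaddition (the C8–C8a and C5–C4a bonds form together) followed by cycloreversion, with no ionic cyclisation. No stereocentre is created in 15: the two bridgehead centres of 14 are transient and vanish on aromatisation, and the C3 carbinol centre, two atoms from the alkyne, has no pathway for epimerisation under neutral thermolysis. The selectivity needed is regiochemical. The unsubstituted diene terminus receives electron density from both methoxy groups and carries the largest HOMO coefficient, so it bonds to the electrophilic β-carbon of the ynoate; the methoxy-bearing terminus bonds to the α-carbon, placing the ester between the C8 methoxy group and the side chain. The silyl ethers and the methyl ester are inert to these conditions, and the excess of 13 with a radical inhibitor compensates for thermal self-consumption of the diene.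

**Step 8**
Reactants: 15 methyl (R)-2-[2,13-bis(tert-butyldimethylsilyloxy)tridecyl]-4,6-dimethoxybenzoate
Product: 17 (R)-3-(11-hydroxyundecyl)-6,8-dimethoxyisochroman-1-one, via diol ester 16 (not isolated)
Conditions: p-TsOH·H2O (0.3 equiv), MeOH, 45 °C; then solvent exchange to PhMe, 80 °C
Reagents that add atoms: none
Why: Acid-catalysed methanolysis of both silyl ethers, then intramolecular transesterification (six-membered lactonisation), driven by removal of methanol on the solvent switch; the C3–O bond is not broken, so the configuration is retained.

**Step 9**
Reactants: 17 (R)-3-(11-hydroxyundecyl)-6,8-dimethoxyisochroman-1-one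
Product: 18 (R)-8-hydroxy-3-(11-hydroxyundecyl)-6-methoxyisochroman-1-one
Conditions: BCl3 (3 equiv), CH2Cl2, −78 → 0 °C; then H2O
Reagents that add atoms: none
Why: Chelation-controlled Lewis acid cleavage of an aryl methyl ether: boron bridges the C1 carbonyl oxygen and the peri C8 methoxy oxygen, and chloride removes that activated methyl group by SN2. The C6 methoxy group cannot chelate and should stay; the primary alcohol is held as a borate and freed on hydrolysis.

## Compound list

1 | 10-bromodecan-1-ol | OCCCCCCCCCCBr | starting material
2 | (10-bromodecyloxy)(tert-butyl)dimethylsilane | CC(C)(C)[Si](C)(C)OCCCCCCCCCCBr | intermediate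
3 | (R)-epichlorohydrin, (R)-2-(chloromethyl)oxirane | ClC[C@H]1CO1 | starting material
4 | [10-(tert-butyldimethylsilyloxy)decyl]magnesium bromide | CC(C)(C)[Si](C)(C)OCCCCCCCCCC[Mg]Br | intermediate (not isolated)
5 | (R)-1-chloro-13-(tert-butyldimethylsilyloxy)tridecan-2-ol, present as its bromomagnesium alkoxide | ClC[C@H](O)CCCCCCCCCCCO[Si](C)(C)C(C)(C)C | intermediate (not isolated)
6 | (R)-tert-butyldimethyl{[11-(oxiran-2-yl)undecyl]oxy}silane | CC(C)(C)[Si](C)(C)OCCCCCCCCCCC[C@@H]1CO1 | intermediate
7 | methyl propiolate | C#CC(=O)OC | starting material
8 | lithium methyl propiolate (methyl 3-lithioprop-2-ynoate) | [Li]C#CC(=O)OC | intermediate (not isolated)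
9 | methyl (R)-5-hydroxy-16-(tert-butyldimethylsilyloxy)hexadec-2-ynoate | COC(=O)C#CC[C@H](O)CCCCCCCCCCCO[Si](C)(C)C(C)(C)C | intermediate
10 | methyl (R)-5,16-bis(tert-butyldimethylsilyloxy)hexadec-2-ynoate | COC(=O)C#CC[C@@H](CCCCCCCCCCCO[Si](C)(C)C(C)(C)C)O[Si](C)(C)C(C)(C)C | intermediate
11 | 1,3-dimethoxybenzene | COc1cccc(OC)c1 | starting material
12 | 1,5-dimethoxycyclohexa-1,4-diene | COC1=CCC=C(OC)C1 | intermediate
13 | 1,3-dimethoxycyclohexa-1,3-diene | COC1=CC(OC)=CCC1 | intermediate
14 | methyl 3-[(R)-2,13-bis(tert-butyldimethylsilyloxy)tridecyl]-1,5-dimethoxybicyclo[2.2.2]octa-2,5-diene-2-carboxylate (both bridgehead diastereomers) | COC(=O)C1=C(C[C@@H](CCCCCCCCCCCO[Si](C)(C)C(C)(C)C)O[Si](C)(C)C(C)(C)C)C2CCC1(OC)C=C2OC | intermediate (not isolated)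
15 | methyl (R)-2-[2,13-bis(tert-butyldimethylsilyloxy)tridecyl]-4,6-dimethoxybenzoate | COC(=O)c1c(OC)cc(OC)cc1C[C@@H](CCCCCCCCCCCO[Si](C)(C)C(C)(C)C)O[Si](C)(C)C(C)(C)C | intermediate
16 | methyl (R)-2-(2,13-dihydroxytridecyl)-4,6-dimethoxybenzoate | COC(=O)c1c(OC)cc(OC)cc1C[C@@H](CCCCCCCCCCCO)O | intermediate (not isolated)
17 | (R)-3-(11-hydroxyundecyl)-6,8-dimethoxyisochroman-1-one | COc1cc(OC)c2c(c1)C[C@@H](CCCCCCCCCCCO)OC2=O | intermediate
18 | (R)-8-hydroxy-3-(11-hydroxyundecyl)-6-methoxyisochroman-1-one | COc1cc(O)c2c(c1)C[C@@H](CCCCCCCCCCCO)OC2=O | target

## Step count and risk assessment

Total step count: 9. Longest linear sequence: 7 steps (steps 1, 2, 3, 4, 7, 8, 9); steps 5 and 6 form a two-step branch that joins at step 7.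

**Step 7 (key step).** The most likely failure is a rate problem. Cycloaddition of the internal, β-branched ynoate may be slower than thermal self-consumption of the diene (dimerisation, or hydrogen transfer back to the aromatic level), so conversion could stall. Traces of acid from enol ether decomposition could also begin to remove silyl groups at this temperature.
Fallback: set out from 6 and build on a bought arene instead of making ring A.
- The Grignard reagent of 1-bromo-3,5-dimethoxybenzene F1 (Mg, THF) would open 6 at its CH2 terminus under CuI catalysis to give (R)-1-(3,5-dimethoxyphenyl)-13-(tert-butyldimethylsilyloxy)tridecan-2-ol F2.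
- NBS in MeCN at 0 °C should brominate the ring position ortho to the side chain and para to a methoxy group, giving (R)-1-(2-bromo-3,5-dimethoxyphenyl)-13-(tert-butyldimethylsilyloxy)tridecan-2-ol F3.
- n-BuLi (2.2 equiv, THF, −78 °C; alkoxide formation then bromine–lithium exchange), CO2 and acidification would give the hydroxy acid, which should close to (R)-3-[11-(tert-butyldimethylsilyloxy)undecyl]-6,8-dimethoxyisochroman-1-one F4.
- The acidic methanol of step 8 would remove the silyl group, and the route is rejoined at 17.

**Step 3.** The lithiated propiolate may decompose by self-condensation if the temperature drifts above −78 °C. The Lewis acid may divert the epoxide through rearrangement or fluoride opening, and butyllithium may attack the ester if deprotonation is incomplete.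
Fallback: set out from 6 and separate the C–C bond formation from the introduction of the ester.
- LiC≡CH·H2N(CH2)2NH2 in DMSO at rt, with no Lewis acid, would open 6 to (R)-15-(tert-butyldimethylsilyloxy)pentadec-1-yn-4-ol F5.
- TBSOTf and 2,6-lutidine would give (R)-4,15-bis(tert-butyldimethylsilyloxy)pentadec-1-yne F6.
- Deprotonation with n-BuLi (THF, −78 °C) and trapping with methyl chloroformate would give 10, where the route is rejoined.

**Step 9.** Site selectivity may be lost (cleavage also at C6 on warming), or cleavage at C8 may be incomplete because the free primary alcohol binds part of the Lewis acid.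
Fallback: set out from 17 and replace selective cleavage by selective alkylation.
- BBr3 in excess (CH2Cl2, −78 → 0 °C, kept cold to limit bromination of the borate-bound primary alcohol) would remove both methyl groups, giving (R)-6,8-dihydroxy-3-(11-hydroxyundecyl)isochroman-1-one F7.
- MeI (1.05 equiv) with K2CO3 in acetone at rt should methylate only the C6 phenol, which is the more acidic (para to the carbonyl) and is not hydrogen-bonded, whereas the C8 phenol is chelated to the lactone carbonyl. This gives 18 directly.

**Step 2.** Enantiomeric purity may erode through attack of the organometallic at the chloromethyl carbon (which after closure leads to the mirror-image oxirane) or through chloride-induced opening and reclosure of 3. Homocoupling during Grignard formation would waste 2.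
Fallback: set out from 2 and obtain the configuration by resolution instead of from the chiral pool.
- Grignard reagent 4 and allyl bromide would give tert-butyldimethyl(tridec-12-en-1-yloxy)silane F8.
- mCPBA in CH2Cl2 would give racemic tert-butyldimethyl{[11-(oxiran-2-yl)undecyl]oxy}silane F9.
- Hydrolytic kinetic resolution with (salen)Co(OAc) (trivalent cobalt; salen = N,N'-bis(3,5-di-tert-butylsalicylidene)cyclohexane-1,2-diamine dianion) and 0.55 equiv H2O, using the catalyst enantiomer that hydrolyses the (S)-epoxide to (S)-13-(tert-butyldimethylsilyloxy)tridecane-1,2-diol F10, would leave 6, where the route is rejoined.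

## Further compounds

F1 | step 7 | 1-bromo-3,5-dimethoxybenzene | COc1cc(Br)cc(OC)c1
F2 | step 7 | (R)-1-(3,5-dimethoxyphenyl)-13-(tert-butyldimethylsilyloxy)tridecan-2-ol | COc1cc(OC)cc(C[C@H](O)CCCCCCCCCCCO[Si](C)(C)C(C)(C)C)c1
F3 | step 7 | (R)-1-(2-bromo-3,5-dimethoxyphenyl)-13-(tert-butyldimethylsilyloxy)tridecan-2-ol | COc1cc(OC)c(Br)c(C[C@H](O)CCCCCCCCCCCO[Si](C)(C)C(C)(C)C)c1
F4 | step 7 | (R)-3-[11-(tert-butyldimethylsilyloxy)undecyl]-6,8-dimethoxyisochroman-1-one | COc1cc(OC)c2c(c1)C[C@@H](CCCCCCCCCCCO[Si](C)(C)C(C)(C)C)OC2=O
F5 | step 3 | (R)-15-(tert-butyldimethylsilyloxy)pentadec-1-yn-4-ol | C#CC[C@H](O)CCCCCCCCCCCO[Si](C)(C)C(C)(C)C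
F6 | step 3 | (R)-4,15-bis(tert-butyldimethylsilyloxy)pentadec-1-yne | C#CC[C@@H](CCCCCCCCCCCO[Si](C)(C)C(C)(C)C)O[Si](C)(C)C(C)(C)C
F7 | step 9 | (R)-6,8-dihydroxy-3-(11-hydroxyundecyl)isochroman-1-one | Oc1cc(O)c2c(c1)C[C@@H](CCCCCCCCCCCO)OC2=O
F8 | step 2 | tert-butyldimethyl(tridec-12-en-1-yloxy)silane | C=CCCCCCCCCCCCO[Si](C)(C)C(C)(C)C
F9 | step 2 | racemic tert-butyldimethyl{[11-(oxiran-2-yl)undecyl]oxy}silane | CC(C)(C)[Si](C)(C)OCCCCCCCCCCCC1CO1
F10 | step 2 | (S)-13-(tert-butyldimethylsilyloxy)tridecane-1,2-diol | OC[C@@H](O)CCCCCCCCCCCO[Si](C)(C)C(C)(C)C
A1 | alternative 1 | racemic 2-(11-hydroxyundecyl)-5,7-dimethoxyindan-1-one | COc1cc(OC)c2c(c1)CC(CCCCCCCCCCCO)C2=O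
A2 | alternative 1 | (R)-3-(11-hydroxyundecyl)-6,8-dimethoxyisochroman-1-one | COc1cc(OC)c2c(c1)C[C@@H](CCCCCCCCCCCO)OC2=O
A3 | alternative 2 | 2,4-dimethoxybenzoic acid | COc1ccc(C(=O)O)c(OC)c1
A4 | alternative 2 | 13-(tert-butyldimethylsilyloxy)-1-[dimethyl(oxo)-λ6-sulfanylidene]tridecan-2-one | CC(C)(C)[Si](C)(C)OCCCCCCCCCCCC(=O)C=S(C)(C)=O
A5 | alternative 2 | 3-[11-(tert-butyldimethylsilyloxy)undecyl]-6,8-dimethoxy-1H-isochromen-1-one | COc1cc(OC)c2c(c1)C=C(CCCCCCCCCCCO[Si](C)(C)C(C)(C)C)OC2=O
A6 | alternative 2 | (R)-3-[11-(tert-butyldimethylsilyloxy)undecyl]-6,8-dimethoxyisochroman-1-one | COc1cc(OC)c2c(c1)C[C@@H](CCCCCCCCCCCO[Si](C)(C)C(C)(C)C)OC2=O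
A7 | alternative 3 | 6-[(R)-6,17-bis(tert-butyldimethylsilyloxy)-2,4-dioxoheptadecyl]-2,2-dimethyl-4H-1,3-dioxin-4-one | CC1(C)OC(=O)C=C(CC(=O)CC(=O)C[C@@H](CCCCCCCCCCCO[Si](C)(C)C(C)(C)C)O[Si](C)(C)C(C)(C)C)O1
A8 | alternative 3 | (R)-5-[2,13-bis(tert-butyldimethylsilyloxy)tridecyl]-7-hydroxy-2,2-dimethyl-4H-benzo[d][1,3]dioxin-4-one | CC1(C)OC(=O)c2c(C[C@@H](CCCCCCCCCCCO[Si](C)(C)C(C)(C)C)O[Si](C)(C)C(C)(C)C)cc(O)cc2O1
A9 | alternative 3 | (R)-5-[2,13-bis(tert-butyldimethylsilyloxy)tridecyl]-7-methoxy-2,2-dimethyl-4H-benzo[d][1,3]dioxin-4-one | CC1(C)OC(=O)c2c(C[C@@H](CCCCCCCCCCCO[Si](C)(C)C(C)(C)C)O[Si](C)(C)C(C)(C)C)cc(OC)cc2O1
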